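**Retrosynthetic overview**

- The strategy rests on the (Z)-5-ylidene tetronic acid: the butenolide ring O1–C2(=O)–C3(CH3)=C4(OH)–C5 with the exocyclic C5=C6 bond. O1 and the hydrogen on C6 stand trans, which is the pattern left by anti addition of a carboxyl O–H across a C5≡C6 triple bond.
- The butenolide is the only ring made, and it is made last, since both furans are bought. Silver-catalysed 5-exo-dig lactonisation of the (E)-3-methoxy-2-methyl-2-en-4-ynoic acid forms O1–C5, the ring and the Z olefin together, and SN2 O-demethylation then frees the tetronic acid.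
- C4–C5 comes from Sonogashira coupling of the side-chain alkyne with methyl (Z)-3-iodo-3-methoxy-2-methylacrylate, whose geometry is set by ester-directed β-lithiation. Acylating the acetylide with a methylmalonyl electrophile is avoided because its acidic C–H would only protonate the acetylide, and O-methylating a keto ester would leave the enol ether geometry open.
- C5≡C6 comes from the C6 aldehyde (Ohira–Bestmann), C7 (S) from (R)-3-bromo-2-methylpropan-1-ol, C11=C12 (Z) from syn carbocupration of propyne with iodinolysis, and C12–C13 from B-alkyl Suzuki–Miyaura coupling.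
- The bis-furan comes from 3-furyllithium plus 4-bromo-2-furaldehyde, followed by ionic deoxygenation and vinylation.

Key step: step 16

Remark: atom labels follow the target throughout (O1, C2–C5 ring, C6 exocyclic CH, C7 stereocentre, C8–C10, C11=C12, C13, C14). The target is handled as the 4-hydroxy enol tautomer of its SMILES. The bis-furyl carbinol of step 5 is made as the racemate because its stereocentre is removed in step 6.

**Step 1**
Reactants: 1 (R)-3-bromo-2-methylpropan-1-ol
Product: 2 (R)-(3-bromo-2-methylpropoxy)(tert-butyl)dimethylsilane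
Conditions: TBSCl, imidazole, CH2Cl2, 0 °C to rt
Reagents that add atoms: tert-butyldimethylsilyl chloride, CC(C)(C)[Si](C)(C)Cl
Why: Imidazole-promoted silylation masks the future C6 oxygen as an ether that withstands Grignard, organocopper and palladium chemistry, and the stereocentre is not touched.

**Step 2**
Reactants: 2 (R)-(3-bromo-2-methylpropoxy)(tert-butyl)dimethylsilane; 3 ethylene oxide
Product: 5 (S)-5-[(tert-butyldimethylsilyl)oxy]-4-methylpentan-1-ol, via Grignard reagent 4 (not isolated)
Conditions: Mg, THF, 40 °C; then CuI (10 mol %), ethylene oxide (THF solution), −30 to 0 °C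
Reagents that add atoms: none
Why: Copper-catalysed opening of an epoxide by a Grignard reagent adds C9 and C10 in one operation, and C7 is not involved (R becomes S only because the substituent priorities change).

**Step 3**
Reactants: 5 (S)-5-[(tert-butyldimethylsilyl)oxy]-4-methylpentan-1-ol
Product: 6 (S)-[(5-bromo-2-methylpentyl)oxy](tert-butyl)dimethylsilane
Conditions: CBr4, PPh3, CH2Cl2, 0 °C
Reagents that add atoms: carbon tetrabromide, BrC(Br)(Br)Br
Why: The Appel reaction converts the primary alcohol into the bromide under neutral conditions that leave the silyl ether intact.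

**Step 4**
Reactants: 6 (S)-[(5-bromo-2-methylpentyl)oxy](tert-butyl)dimethylsilane; 7 propyne
Product: 11 (S,Z)-tert-butyl[(7-iodo-2,6-dimethylhept-6-en-1-yl)oxy]dimethylsilane, via Grignard reagent 8 (not isolated), via alkylcopper 9 (not isolated), via (Z)-vinylcopper 10 (not isolated)
Conditions: Mg, Et2O, reflux; CuBr·SMe2 (1 equiv), Et2O/Me2S, −45 °C; propyne, −25 °C; I2, THF, −78 to 0 °C
Reagents that add atoms: iodine, II
Why: In the Normant carbocupration the alkylcopper adds syn to propyne, with the alkyl group on the internal carbon and copper on the terminal one, and iodinolysis with retention leaves C10 and iodine cis, which is the Z geometry of C11=C12.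

**Step 5**
Reactants: 12 3-bromofuran; 13 4-bromo-2-furaldehyde
Product: 15 (4-bromofuran-2-yl)(furan-3-yl)methanol (racemic), via 3-furyllithium 14 (not isolated)
Conditions: n-BuLi, Et2O, −78 °C; then 13, THF, −78 °C
Reagents that add atoms: none
Why: Bromine–lithium exchange is followed by 1,2-addition to the aldehyde; at −78 °C 3-furyllithium does not isomerise to the 2-lithio isomer, and carbonyl addition outruns exchange with the ring bromine of 13.

**Step 6**
Reactants: 15 (4-bromofuran-2-yl)(furan-3-yl)methanol
Product: 16 4-bromo-2-(furan-3-ylmethyl)furan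
Conditions: Et3SiH (3 equiv), TFA (2 equiv), CH2Cl2, −20 to 0 °C
Reagents that add atoms: none
Why: In this ionic hydrogenation the carbinol, flanked by two furans, ionises readily at low temperature and excess silane should trap the cation by hydride transfer before it attacks a furan ring; the C–Br bond is inert.

**Step 7**
Reactants: 16 4-bromo-2-(furan-3-ylmethyl)furan
Product: 17 4-ethenyl-2-(furan-3-ylmethyl)furan
Conditions: vinylboronic acid pinacol ester, PdCl2(dppf) (5 mol %), K2CO3, dioxane/H2O, 80 °C
Reagents that add atoms: vinylboronic acid pinacol ester, C=CB1OC(C)(C)C(C)(C)O1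
Why: Suzuki–Miyaura vinylation of the heteroaryl bromide installs C13 and C14 under basic conditions that furans tolerate.

**Step 8**
Reactants: 17 4-ethenyl-2-(furan-3-ylmethyl)furan; 11 (S,Z)-tert-butyl[(7-iodo-2,6-dimethylhept-6-en-1-yl)oxy]dimethylsilane
Product: 19 tert-butyldimethylsilyl ether of (2S,6Z)-9-[5-(furan-3-ylmethyl)furan-3-yl]-2,6-dimethylnon-6-en-1-ol, via B-alkyl-9-BBN 18 (not isolated)
Conditions: 9-BBN-H, THF, 0 °C to rt; then 11, PdCl2(dppf) (5 mol %), AsPh3, Cs2CO3, DMF/THF/H2O, rt
Reagents that add atoms: none
Why: Anti-Markovnikov hydroboration of the vinyl group by 9-BBN (the furans are inert) is followed by B-alkyl Suzuki–Miyaura coupling, in which oxidative addition and reductive elimination keep the alkene configuration, so the Z geometry passes into the C12–C13 coupled product.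

**Step 9**
Reactants: 19 silyl ether
Product: 20 (2S,6Z)-9-[5-(furan-3-ylmethyl)furan-3-yl]-2,6-dimethylnon-6-en-1-ol
Conditions: TBAF, THF, 0 °C to rt
Reagents that add atoms: none
Why: Fluoride-induced desilylation frees the primary alcohol without acid, so the furans and the trisubstituted olefin are left alone.

**Step 10**
Reactants: 20 (2S,6Z)-alcohol
Product: 21 (2S,6Z)-9-[5-(furan-3-ylmethyl)furan-3-yl]-2,6-dimethylnon-6-enal
Conditions: Dess–Martin periodinane, CH2Cl2, 0 °C to rt; used directly
Reagents that add atoms: none
Why: Dess–Martin oxidation stops at the aldehyde under nearly neutral conditions, which spares the furans and should not epimerise the α-stereocentre C7.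

**Step 11**
Reactants: 21 (2S,6Z)-aldehyde
Product: 22 2-(furan-3-ylmethyl)-4-[(3Z,8S)-4,8-dimethyldec-3-en-9-yn-1-yl]furan
Conditions: dimethyl (1-diazo-2-oxopropyl)phosphonate, K2CO3, MeOH, 0 °C to rt
Reagents that add atoms: dimethyl (1-diazo-2-oxopropyl)phosphonate, CC(=O)C(=[N+]=[N-])P(=O)(OC)OC
Why: In the Ohira–Bestmann homologation the diazophosphonate anion released by methanolysis olefinates the aldehyde, and the diazoalkene loses N2 with a 1,2-hydrogen shift to give C5≡C6; the mild carbonate base should leave C7 untouched.

**Step 12**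
Reactants: 23 methyl propionate; 24 methyl formate
Product: 26 methyl (E)-3-methoxy-2-methylacrylate, via sodium formyl enolate 25 (not isolated)
Conditions: NaH, HCO2Me (excess), THF, 0 °C to rt; then Me2SO4, DMF, rt; distillation
Reagents that add atoms: dimethyl sulfate, COS(=O)(=O)OC
Why: Crossed Claisen formylation is followed by O-alkylation of the formyl-ester enolate with a hard methylating agent in a dipolar aprotic medium, which favours the more stable E β-methoxyacrylate (methoxy trans to the ester); any Z isomer is removed by distillation.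

**Step 13**
Reactants: 26 methyl (E)-3-methoxy-2-methylacrylate
Product: 28 methyl (Z)-3-iodo-3-methoxy-2-methylacrylate, via chelated vinyllithium 27 (not isolated)
Conditions: LDA (commercial solution), THF, −90 °C; then I2, THF, −90 to −40 °C; used without storage
Reagents that add atoms: iodine, II
Why: This is an ester-directed vinylic lithiation of a β-alkoxyacrylate, in which the only vinylic hydrogen is acidified by the geminal methoxy group and lies cis to the ester carbonyl; the carbonyl chelates lithium and holds the configuration at −90 °C, and iodine traps the vinyllithium with retention.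

**Step 14**
Reactants: 22 terminal alkyne; 28 methyl (Z)-3-iodo-3-methoxy-2-methylacrylate
Product: 29 methyl (2E,6S,10Z)-13-[5-(furan-3-ylmethyl)furan-3-yl]-3-methoxy-2,6,10-trimethyltrideca-2,10-dien-4-ynoate
Conditions: PdCl2(PPh3)2 (5 mol %), CuI (10 mol %), Et3N, THF (degassed), rt
Reagents that add atoms: none
Why: In the Sonogashira coupling zerovalent palladium inserts into the C–I bond with retention and the copper acetylide of 22 delivers the alkynyl group, so C4–C5 forms with the alkyne cis to the ester (E enol ether); a tertiary amine is used so that no addition–elimination occurs at C4.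

**Step 15**
Reactants: 29 methyl ester
Product: 30 (2E,6S,10Z)-13-[5-(furan-3-ylmethyl)furan-3-yl]-3-methoxy-2,6,10-trimethyltrideca-2,10-dien-4-ynoic acid
Conditions: LiOH·H2O, THF/MeOH/H2O, rt to 40 °C; then 0.5 M HCl to pH 4, 0 °C
Reagents that add atoms: lithium hydroxide (supplies the carboxyl OH oxygen), [Li+].[OH-]
Why: In this saponification hydroxide is far too weak a base to remove the propargylic C7 hydrogen, the donor methoxy group blunts conjugate addition, and cold acidification to pH 4 spares the enol ether and the furans.

**Step 16**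
Reactants: 30 (E)-3-methoxy-2-methyl-2-en-4-ynoic acid carrying the full side chain
Product: 32 (5Z)-5-{(2S,6Z)-9-[5-(furan-3-ylmethyl)furan-3-yl]-2,6-dimethylnon-6-en-1-ylidene}-4-methoxy-3-methylfuran-2(5H)-one, via vinylsilver adduct 31 (not isolated)
Conditions: Ag2CO3 (10 mol %), DMF, rt, dark
Reagents that add atoms: none
Why: Ag2CO3 converts part of 30 into its silver carboxylate while monovalent silver binds the C5≡C6 triple bond; the carboxylate oxygen attacks the near carbon C5 from the side opposite to the metal (anti oxyargentation) to give vinylsilver 31, and a further molecule of 30 protonates the C6–Ag bond with retention and returns the catalyst. The closest known reaction type is the silver-catalysed lactonisation of (Z)-2-en-4-ynoic acids to (Z)-γ-alkylidenebutenolides. The single ring closed, the butenolide O1–C2–C3–C4–C5, forms in the 5-exo-dig mode through the new O1–C5 bond. No stereocentre is made: the new stereo-element is the C5=C6 geometry, which anti addition fixes as Z because O1 and the C6 hydrogen end up trans, and C7 keeps its S configuration because nothing in the medium is basic enough to remove the propargylic hydrogen. The step needs 5-exo closure to win over 6-endo closure at C6 (2-pyranone formation): the E enol ether holds the carboxyl oxygen next to C5, the C4 methoxy group pushes electron density into the C3–C2 acrylate and so weakens the polarisation that would make the far carbon C6 electrophilic, the branched C7 shields C6, and soft silver is the activator that favours the exo mode in this substrate class.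

**Step 17**
Reactants: 32 4-O-methyl ether of the target
Product: 33 (5Z)-5-{(2S,6Z)-9-[5-(furan-3-ylmethyl)furan-3-yl]-2,6-dimethylnon-6-en-1-ylidene}-4-hydroxy-3-methylfuran-2(5H)-one (target)
Conditions: n-PrSLi (from n-PrSH and n-BuLi), HMPA/THF, rt; then cold dilute HCl to pH 3
Reagents that add atoms: none
Why: The soft thiolate dealkylates the vinylogous methyl ester by SN2 attack at the O-methyl carbon and expels the well-stabilised tetronate anion, so that neither olefin, C7 nor the furans should be affected.

**Compound list**

1 | (R)-3-bromo-2-methylpropan-1-ol | OC[C@@H](C)CBr | starting material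
2 | (R)-(3-bromo-2-methylpropoxy)(tert-butyl)dimethylsilane | CC(C)(C)[Si](C)(C)OC[C@@H](C)CBr | intermediate
3 | ethylene oxide | C1CO1 | starting material
4 | (R)-{3-[(tert-butyldimethylsilyl)oxy]-2-methylpropyl}magnesium bromide | CC(C)(C)[Si](C)(C)OC[C@@H](C)C[Mg]Br | intermediate
5 | (S)-5-[(tert-butyldimethylsilyl)oxy]-4-methylpentan-1-ol | CC(C)(C)[Si](C)(C)OC[C@@H](C)CCCO | intermediate
6 | (S)-[(5-bromo-2-methylpentyl)oxy](tert-butyl)dimethylsilane | CC(C)(C)[Si](C)(C)OC[C@@H](C)CCCBr | intermediate
7 | propyne | CC#C | starting material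
8 | (S)-{5-[(tert-butyldimethylsilyl)oxy]-4-methylpentyl}magnesium bromide | CC(C)(C)[Si](C)(C)OC[C@@H](C)CCC[Mg]Br | intermediate
9 | (S)-{5-[(tert-butyldimethylsilyl)oxy]-4-methylpentyl}copper (MgBr2/SMe2 complex) | CC(C)(C)[Si](C)(C)OC[C@@H](C)CCC[Cu] | intermediate
10 | (1Z,6S)-{7-[(tert-butyldimethylsilyl)oxy]-2,6-dimethylhept-1-en-1-yl}copper | CC(C)(C)[Si](C)(C)OC[C@@H](C)CCC/C(C)=C\[Cu] | intermediate
11 | (S,Z)-tert-butyl[(7-iodo-2,6-dimethylhept-6-en-1-yl)oxy]dimethylsilane | CC(C)(C)[Si](C)(C)OC[C@@H](C)CCC/C(C)=C\I | intermediate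
12 | 3-bromofuran | Brc1ccoc1 | starting material
13 | 4-bromo-2-furaldehyde | O=Cc1cc(Br)co1 | starting material
14 | 3-furyllithium | [Li]c1ccoc1 | intermediate
15 | (4-bromofuran-2-yl)(furan-3-yl)methanol, racemic | OC(c1cc(Br)co1)c1ccoc1 | intermediate
16 | 4-bromo-2-(furan-3-ylmethyl)furan | Brc1coc(Cc2ccoc2)c1 | intermediate
17 | 4-ethenyl-2-(furan-3-ylmethyl)furan | C=Cc1coc(Cc2ccoc2)c1 | intermediate
18 | 9-{2-[5-(furan-3-ylmethyl)furan-3-yl]ethyl}-9-borabicyclo[3.3.1]nonane | C(Cc1coc(Cc2ccoc2)c1)B1C2CCCC1CCC2 | intermediate
19 | tert-butyldimethylsilyl ether of (2S,6Z)-9-[5-(furan-3-ylmethyl)furan-3-yl]-2,6-dimethylnon-6-en-1-ol | CC(C)(C)[Si](C)(C)OC[C@@H](C)CCC/C(C)=C\CCc1coc(Cc2ccoc2)c1 | intermediate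
20 | (2S,6Z)-9-[5-(furan-3-ylmethyl)furan-3-yl]-2,6-dimethylnon-6-en-1-ol | OC[C@@H](C)CCC/C(C)=C\CCc1coc(Cc2ccoc2)c1 | intermediate
21 | (2S,6Z)-9-[5-(furan-3-ylmethyl)furan-3-yl]-2,6-dimethylnon-6-enal | O=C[C@@H](C)CCC/C(C)=C\CCc1coc(Cc2ccoc2)c1 | intermediate
22 | 2-(furan-3-ylmethyl)-4-[(3Z,8S)-4,8-dimethyldec-3-en-9-yn-1-yl]furan | C#C[C@@H](C)CCC/C(C)=C\CCc1coc(Cc2ccoc2)c1 | intermediate
23 | methyl propionate | CCC(=O)OC | starting material
24 | methyl formate | COC=O | starting material
25 | sodium enolate of methyl 2-formylpropanoate | [Na+].COC(=O)C(C)=C[O-] | intermediate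
26 | methyl (E)-3-methoxy-2-methylacrylate | COC(=O)/C(C)=C/OC | intermediate
27 | methyl 3-lithio-3-methoxy-2-methylacrylate, lithium cis to the ester | COC(=O)/C(C)=C(/OC)[Li] | intermediate
28 | methyl (Z)-3-iodo-3-methoxy-2-methylacrylate, iodine cis to the ester | COC(=O)/C(C)=C(/OC)I | intermediate
29 | methyl (2E,6S,10Z)-13-[5-(furan-3-ylmethyl)furan-3-yl]-3-methoxy-2,6,10-trimethyltrideca-2,10-dien-4-ynoate | COC(=O)/C(C)=C(OC)\C#C[C@@H](C)CCC/C(C)=C\CCc1coc(Cc2ccoc2)c1 | intermediate
30 | (2E,6S,10Z)-13-[5-(furan-3-ylmethyl)furan-3-yl]-3-methoxy-2,6,10-trimethyltrideca-2,10-dien-4-ynoic acid | OC(=O)/C(C)=C(OC)\C#C[C@@H](C)CCC/C(C)=C\CCc1coc(Cc2ccoc2)c1 | intermediate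
31 | vinylsilver adduct, silver on C6 trans to O1 | CC1=C(OC)/C(=C(\[Ag])[C@@H](C)CCC/C(C)=C\CCc2coc(Cc3ccoc3)c2)OC1=O | intermediate
32 | (5Z)-5-{(2S,6Z)-9-[5-(furan-3-ylmethyl)furan-3-yl]-2,6-dimethylnon-6-en-1-ylidene}-4-methoxy-3-methylfuran-2(5H)-one | CC1=C(OC)/C(=C/[C@@H](C)CCC/C(C)=C\CCc2coc(Cc3ccoc3)c2)OC1=O | intermediate
33 | (5Z)-5-{(2S,6Z)-9-[5-(furan-3-ylmethyl)furan-3-yl]-2,6-dimethylnon-6-en-1-ylidene}-4-hydroxy-3-methylfuran-2(5H)-one | CC1=C(O)/C(=C/[C@@H](C)CCC/C(C)=C\CCc2coc(Cc3ccoc3)c2)OC1=O | target

**Step count**

Total step count: 17.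
Longest linear sequence: 12 steps (steps 1–4, 8–11 and 14–17).

**Steps most likely to fail**

**Step 16.** Closure in the 6-endo mode at C6 may compete with the 5-exo mode, or turnover may stall because the donor-substituted enyne is poorly activated.
- The fallback gives up the alkyne closure for an aldol–elimination on a preformed ring. It sets out from aldehyde 21 and comes back at 32.
- Commercial 3-methyltetronic acid is O-methylated (Me2SO4, K2CO3, acetone) to 4-methoxy-3-methylfuran-2(5H)-one F1.
- The C5 lithium dienolate of F1 (LDA, THF, −78 °C) adds to 21 to give the aldol adduct F2. This forms as a mixture at C5 and C6, which is of no consequence.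
- Mesylation (MsCl, Et3N, CH2Cl2, 0 °C) gives the mesylate F3. DBU-induced E1cB elimination should then give the more stable Z ylidene 32.

**Step 14 (together with the supply of its iodide from step 13).** The iodide partner may be lost by hydrolysis or addition–elimination before oxidative addition, and the valuable alkyne may undergo oxidative homocoupling.
- The fallback builds the enol ether from a keto ester. It sets out from alkyne 22 and comes back at ester 29.
- Deprotonation with n-BuLi and formylation with DMF would give the ynal F4.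
- Aldol addition of the lithium enolate of methyl propionate 23 (LDA, THF, −78 °C) would give the propargylic β-hydroxy ester F5 as a diastereomer mixture. Here the acidic partner acts as the nucleophile, so no acetylide is quenched.
- Dess–Martin oxidation would give the β-keto ester F6.
- O-Methylation of its non-chelated caesium enolate (Cs2CO3, Me2SO4, DMF, 0 °C) should favour the E enol ether 29, because the free enolate keeps its two oxygens apart. The geometric isomer is removed by chromatography.

**Step 6.** Acid-induced oligomerisation may occur through Friedel–Crafts attack of the furfuryl cation on a furan ring before hydride transfer.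
- The fallback replaces the cationic reduction by a base-mediated one. It sets out from carbinol 15 and comes back at bromide 16.
- MnO2 oxidation (CH2Cl2, rt) would give (4-bromofuran-2-yl)(furan-3-yl)methanone F7, and hydrazine hydrate would convert it into the hydrazone F8.
- Heating F8 with KOH in diethylene glycol (Wolff–Kishner reduction, Huang–Minlon procedure) should give 16 without any carbocation. These are conditions that furans tolerate.

**Further compounds**

F1 | step 16 | 4-methoxy-3-methylfuran-2(5H)-one | COC1=C(C)C(=O)OC1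
F2 | step 16 | aldol adduct, 5-{(2S,6Z)-9-[5-(furan-3-ylmethyl)furan-3-yl]-1-hydroxy-2,6-dimethylnon-6-en-1-yl}-4-methoxy-3-methylfuran-2(5H)-one (mixture at C5 and C6) | CC1=C(OC)C(OC1=O)C(O)[C@@H](C)CCC/C(C)=C\CCc2coc(Cc3ccoc3)c2
F3 | step 16 | mesylate of F2 | CC1=C(OC)C(OC1=O)C(OS(C)(=O)=O)[C@@H](C)CCC/C(C)=C\CCc2coc(Cc3ccoc3)c2
F4 | step 14 | (4S,8Z)-11-[5-(furan-3-ylmethyl)furan-3-yl]-4,8-dimethylundec-8-en-2-ynal | O=CC#C[C@@H](C)CCC/C(C)=C\CCc1coc(Cc2ccoc2)c1
F5 | step 14 | methyl (6S,10Z)-13-[5-(furan-3-ylmethyl)furan-3-yl]-3-hydroxy-2,6,10-trimethyltridec-10-en-4-ynoate (mixture at C2 and C3 of the ester) | COC(=O)C(C)C(O)C#C[C@@H](C)CCC/C(C)=C\CCc1coc(Cc2ccoc2)c1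
F6 | step 14 | methyl (6S,10Z)-13-[5-(furan-3-ylmethyl)furan-3-yl]-2,6,10-trimethyl-3-oxotridec-10-en-4-ynoate | COC(=O)C(C)C(=O)C#C[C@@H](C)CCC/C(C)=C\CCc1coc(Cc2ccoc2)c1
F7 | step 6 | (4-bromofuran-2-yl)(furan-3-yl)methanone | O=C(c1cc(Br)co1)c1ccoc1
F8 | step 6 | hydrazone of (4-bromofuran-2-yl)(furan-3-yl)methanone | NN=C(c1cc(Br)co1)c1ccoc1
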